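Everything rests on cutting the C4–C4a bond of the pyranone ring C. This turns the isoflavone core into a 2-aryl-3-aryloxyacrylic acid whose O1–C2=C3 chain already ties the C4 carboxyl carbon to ring A. One dehydrative intramolecular Friedel–Crafts acylation then closes ring C. It exploits the symmetry of the phloroglucinol-type ring A: the two carbons beside C8a are identical and each is activated by three oxygen donors, so only one chromone can arise. The precursor carries three methyl ethers and a bromine at C3' of ring B. That bromine later takes an allyl group, which cross-metathesis with methacrolein and 1,2-reduction turn into the (E)-4-hydroxy-3-methylbut-2-enyl chain.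

Key step: step 6

Assumption: compounds 5, 7 and 8 are drawn as the E isomers expected to prevail. Any Z isomer formed alongside is carried on unseparated, because step 6 equilibrates the C2=C3 geometry and both isomers end in 10.

Step 1
Reactants: 1 3-bromo-4-methoxyphenylacetic acid
Product: 2 methyl 3-bromo-4-methoxyphenylacetate
Conditions: MeOH, H2SO4 (cat.), reflux
Reagents that add atoms: methanol, CO
Why: Fischer esterification, driven to the ester by the large excess of methanol, touches neither the aryl bromide nor the aryl methyl ether.

Step 2
Reactants: 2 methyl 3-bromo-4-methoxyphenylacetate; 3 methyl formate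
Product: 4 methyl (Z)-2-(3-bromo-4-methoxyphenyl)-3-hydroxyacrylate (hydrogen-bonded enol tautomer of the α-formyl ester)
Conditions: NaH, HCO2Me, THF, 0 °C to rt; then 1 M HCl
Reagents that add atoms: methyl formate 3, COC=O
Why: Crossed Claisen condensation (C-formylation) in which methyl formate has no α-hydrogen and is the more electrophilic ester, the benzylic enolate of 2 attacks it, and deprotonation of the acidic product pulls the equilibrium over, while the methyl/methyl pairing of the two esters makes alkoxide exchange invisible.

Step 3
Reactants: 4 methyl (Z)-2-(3-bromo-4-methoxyphenyl)-3-hydroxyacrylate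
Product: 5 methyl (E)-2-(3-bromo-4-methoxyphenyl)-3-(tosyloxy)acrylate
Conditions: TsCl, Et3N, CH2Cl2, 0 °C to rt
Reagents that add atoms: p-toluenesulfonyl chloride, Cc1ccc(cc1)S(=O)(=O)Cl
Why: O-Sulfonylation of an acidic enol, in which triethylamine forms the delocalised enolate, the hard sulfonyl chloride is attacked through oxygen, and without a chelating metal the tosyloxy group should end up trans to the ester (E), a geometry with no bearing on later steps.

Step 4
Reactants: 5 methyl (E)-2-(3-bromo-4-methoxyphenyl)-3-(tosyloxy)acrylate; 6 3,5-dimethoxyphenol
Product: 7 methyl (E)-2-(3-bromo-4-methoxyphenyl)-3-(3,5-dimethoxyphenoxy)acrylate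
Conditions: K2CO3, DMF, rt to 50 °C
Reagents that add atoms: 3,5-dimethoxyphenol 6, COc1cc(O)cc(OC)c1
Why: Nucleophilic vinylic substitution by addition–elimination, in which the potassium phenoxide adds through oxygen (favoured in a polar aprotic solvent) to the ester-activated β-carbon and the stabilised carbanion expels tosylate, the aryl bromide being inert without a metal catalyst.

Step 5
Reactants: 7 methyl (E)-2-(3-bromo-4-methoxyphenyl)-3-(3,5-dimethoxyphenoxy)acrylate
Product: 8 (E)-2-(3-bromo-4-methoxyphenyl)-3-(3,5-dimethoxyphenoxy)acrylic acid
Conditions: LiOH, THF–H2O, rt; then 1 M HCl, 0 °C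
Reagents that add atoms: lithium hydroxide, [Li+].[OH-]
Why: Saponification by acyl–oxygen cleavage, run without an alcohol cosolvent so that no alkoxide can exchange the aryloxy group by addition–elimination, the carboxylate once formed switching off the electrophilicity of the alkene and cold acidification sparing the enol ether.

Step 6
Reactants: 8 (E)-2-(3-bromo-4-methoxyphenyl)-3-(3,5-dimethoxyphenoxy)acrylic acid
Product: 10 3'-bromo-5,7,4'-trimethoxyisoflavone, via Z-acrylic acid isomer 9 (not isolated)
Conditions: P2O5–MeSO3H (1:10 w/w, Eaton's reagent), dilute (0.05 M), rt to 50 °C; then ice–water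
Reagents that add atoms: none
Why: In the strongly acidic, dehydrating medium the push–pull alkene of 8 is protonated reversibly at C3, rotation about C2–C3 in the oxocarbenium ion and loss of the proton give the Z isomer 9, and the carboxyl group is ionised to an acylium ion that in 9 sits next to ring A. The ring carbon ortho to O1 attacks the acylium carbon, and proton loss from the arenium ion restores aromaticity and leaves the C4–C4a bond. The closest known reaction type is the acid-mediated cyclodehydration of 3-aryloxyacrylic acids to chromones, an intramolecular Friedel–Crafts acylation in which the trans adducts of phenols and propiolates isomerise and close in the same way. Ring C closes as a six-membered ring in a 6-exo mode (the carbon–oxygen multiple bond of the acylium stays outside the ring), with all six ring atoms able to lie in one plane. No stereocentre is formed, and the E/Z question disappears because C2=C3 becomes endocyclic, the irreversible closure draining the E/Z equilibrium through 9. The step needs regioselectivity on ring A and preference for ring A over ring B: the short tether reaches only the two carbons beside C8a, which are the same by symmetry and lie ortho or para to all three oxygen donors, whereas ring B could be reached only through a four-membered ring, and the preformed O1–C2 bond rules out the 3-arylcoumarin mode of union.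

Step 7
Reactants: 10 3'-bromo-5,7,4'-trimethoxyisoflavone
Product: 11 3'-bromo-5,7,4'-trihydroxyisoflavone (3'-bromogenistein)
Conditions: BBr3 (excess), CH2Cl2, −78 °C to rt; then ice–water
Reagents that add atoms: none
Why: Lewis-acid cleavage of aryl methyl ethers, in which BBr3 binds each methoxy oxygen (the C5 one first, helped by chelation to the C4 carbonyl) and bromide removes the methyl group by SN2 attack, carried out at this stage because the aryl bromide and the pyranone tolerate it and no acid-sensitive side chain is yet present.

Step 8
Reactants: 11 3'-bromo-5,7,4'-trihydroxyisoflavone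
Product: 12 3'-bromo-5,7,4'-triacetoxyisoflavone
Conditions: Ac2O, pyridine, DMAP (cat.), rt
Reagents that add atoms: acetic anhydride, CC(=O)OC(C)=O
Why: DMAP-catalysed O-acylation covers all three phenols, the hydrogen-bonded 5-OH included, with acetates that raise solubility, keep the 4'-oxygen from adding to the later enal and come off under very mild base.

Step 9
Reactants: 12 3'-bromo-5,7,4'-triacetoxyisoflavone; 13 allyltributylstannane
Product: 14 3'-allyl-5,7,4'-triacetoxyisoflavone
Conditions: Pd(PPh3)4 (5 mol %), toluene (degassed), 100 °C
Reagents that add atoms: allyltributylstannane 13, C=CC[Sn](CCCC)(CCCC)CCCC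
Why: Migita–Kosugi–Stille coupling through oxidative addition of zerovalent palladium into the C3'–Br bond, allyl transfer from tin and reductive elimination, under neutral base-free conditions that leave the aryl acetates and the pyranone untouched.

Step 10
Reactants: 14 3'-allyl-5,7,4'-triacetoxyisoflavone; 15 methacrolein
Product: 16 5,7,4'-triacetoxy-3'-[(E)-3-methyl-4-oxobut-2-enyl]isoflavone
Conditions: second-generation Grubbs catalyst (H2IMes)(PCy3)Cl2Ru=CHPh (5 mol %), methacrolein (excess), CH2Cl2, 40 °C
Reagents that add atoms: methacrolein 15, C=C(C)C=O
Why: Olefin cross-metathesis between a reactive terminal allylarene and an electron-poor 1,1-disubstituted enal that does not homodimerise, driven by loss of ethene, sets the trisubstituted alkene under thermodynamic control with the formyl group trans to the benzylic CH2 (E), while the hindered, electron-poor C2=C3 of the pyranone does not engage.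

Step 11
Reactants: 16 5,7,4'-triacetoxy-3'-[(E)-3-methyl-4-oxobut-2-enyl]isoflavone
Product: 17 5,7,4'-triacetoxy-3'-[(E)-4-hydroxy-3-methylbut-2-enyl]isoflavone
Conditions: NaBH4, CeCl3·7H2O, MeOH–THF, −20 °C
Reagents that add atoms: none
Why: Luche reduction delivers hydride 1,2 to the cerium-activated aldehyde within minutes at low temperature, faster than attack on the vinylogous-ester carbonyl C4 or on C2, leaves the E alkene unchanged, and any acetate lost to methanolysis is harmless because the next step removes all three.

Step 12
Reactants: 17 5,7,4'-triacetoxy-3'-[(E)-4-hydroxy-3-methylbut-2-enyl]isoflavone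
Product: 18 Vogelin E
Conditions: K2CO3 (cat.), MeOH, 0 °C to rt; then aq. NH4Cl
Reagents that add atoms: none
Why: Base-catalysed transesterification (methanolysis) of aryl acetates, whose phenoxide leaving groups make them the most reactive sites, is mild enough to spare the pyranone from opening at C2, and the near-neutral quench avoids acid-induced cyclisation of the allylic alcohol onto the 4'-OH, so the E geometry is kept.

Compound list
1 | 3-bromo-4-methoxyphenylacetic acid | COc1ccc(CC(=O)O)cc1Br | starting material
2 | methyl 3-bromo-4-methoxyphenylacetate | COC(=O)Cc1ccc(OC)c(Br)c1 | intermediate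
3 | methyl formate | COC=O | starting material
4 | methyl (Z)-2-(3-bromo-4-methoxyphenyl)-3-hydroxyacrylate | COC(=O)/C(=C\O)c1ccc(OC)c(Br)c1 | intermediate
5 | methyl (E)-2-(3-bromo-4-methoxyphenyl)-3-(tosyloxy)acrylate | COC(=O)/C(=C/OS(=O)(=O)c1ccc(C)cc1)c1ccc(OC)c(Br)c1 | intermediate
6 | 3,5-dimethoxyphenol | COc1cc(O)cc(OC)c1 | starting material
7 | methyl (E)-2-(3-bromo-4-methoxyphenyl)-3-(3,5-dimethoxyphenoxy)acrylate | COC(=O)/C(=C/Oc1cc(OC)cc(OC)c1)c1ccc(OC)c(Br)c1 | intermediate
8 | (E)-2-(3-bromo-4-methoxyphenyl)-3-(3,5-dimethoxyphenoxy)acrylic acid | OC(=O)/C(=C/Oc1cc(OC)cc(OC)c1)c1ccc(OC)c(Br)c1 | intermediate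
9 | (Z)-2-(3-bromo-4-methoxyphenyl)-3-(3,5-dimethoxyphenoxy)acrylic acid (not isolated) | OC(=O)/C(=C\Oc1cc(OC)cc(OC)c1)c1ccc(OC)c(Br)c1 | intermediate
10 | 3'-bromo-5,7,4'-trimethoxyisoflavone | COc1ccc(-c2coc3cc(OC)cc(OC)c3c2=O)cc1Br | intermediate
11 | 3'-bromo-5,7,4'-trihydroxyisoflavone | Oc1ccc(-c2coc3cc(O)cc(O)c3c2=O)cc1Br | intermediate
12 | 3'-bromo-5,7,4'-triacetoxyisoflavone | CC(=O)Oc1ccc(-c2coc3cc(OC(C)=O)cc(OC(C)=O)c3c2=O)cc1Br | intermediate
13 | allyltributylstannane | C=CC[Sn](CCCC)(CCCC)CCCC | starting material
14 | 3'-allyl-5,7,4'-triacetoxyisoflavone | C=CCc1cc(-c2coc3cc(OC(C)=O)cc(OC(C)=O)c3c2=O)ccc1OC(C)=O | intermediate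
15 | methacrolein | C=C(C)C=O | starting material
16 | 5,7,4'-triacetoxy-3'-[(E)-3-methyl-4-oxobut-2-enyl]isoflavone | C/C(=C\Cc1cc(-c2coc3cc(OC(C)=O)cc(OC(C)=O)c3c2=O)ccc1OC(C)=O)C=O | intermediate
17 | 5,7,4'-triacetoxy-3'-[(E)-4-hydroxy-3-methylbut-2-enyl]isoflavone | C/C(=C\Cc1cc(-c2coc3cc(OC(C)=O)cc(OC(C)=O)c3c2=O)ccc1OC(C)=O)CO | intermediate
18 | Vogelin E, 5,7,4'-trihydroxy-3'-[(E)-4-hydroxy-3-methylbut-2-enyl]isoflavone | C/C(=C\Cc1cc(-c2coc3cc(O)cc(O)c3c2=O)ccc1O)CO | target

Total step count: 12. Longest linear sequence: 12 steps (1 to 18).

Steps most likely to fail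

**Step 6.** The C3-protonated cation through which 8 isomerises may lose CO2 or shed the aryloxy group. Ring A may also be sulfonylated by the medium or acylated by a second molecule before the acylium closes.
- The fallback gives up the tether and uses the classical deoxybenzoin construction. It sets out from 1 and 6 and comes back to the route at 10.
- Heating 1 and 6 in BF3·OEt2 at about 85 °C should acylate 6 ortho to its hydroxyl group. This is a Friedel–Crafts acylation steered by boron chelation, and it gives 2-(3-bromo-4-methoxyphenyl)-1-(2-hydroxy-4,6-dimethoxyphenyl)ethanone F1.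
- N,N-Dimethylformamide dimethyl acetal in toluene at 90 °C then supplies C2 through the enaminone (E)-2-(3-bromo-4-methoxyphenyl)-3-(dimethylamino)-1-(2-hydroxy-4,6-dimethoxyphenyl)prop-2-en-1-one F2.
- F2 is not isolated. It closes onto the phenol oxygen with loss of dimethylamine to give 10.

**Step 4.** The phenoxide may attack the sulfur of the enol tosylate instead of the β-carbon. This sulfonyl transfer would regenerate the enolate of 4 and consume 6.
- The fallback replaces the sulfonate nucleofuge by a halide, which offers no second electrophilic site. It sets out from 4 and comes back at 7.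
- (Chloromethylene)dimethyliminium chloride in CH2Cl2 (0 °C to reflux) should convert the enol into methyl (E)-2-(3-bromo-4-methoxyphenyl)-3-chloroacrylate F3. This deoxychlorination is well established for enols of 1,3-dicarbonyl compounds.
- F3 with 6 and K2CO3 in DMF then undergoes the same addition–elimination to give 7.

**Step 10.** Ruthenium hydride species formed by catalyst decay may move the allyl double bond into conjugation with ring B, or the reaction may stall at the homodimer of 14.
- The fallback builds the trisubstituted alkene by carbonyl olefination instead of metathesis. It sets out from 14 and comes back at 16.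
- Lemieux–Johnson cleavage of the terminal alkene (OsO4 cat., NaIO4, 2,6-lutidine, dioxane–water, rt) gives 2-[2-acetoxy-5-(5,7-diacetoxy-4-oxo-4H-chromen-3-yl)phenyl]acetaldehyde F4.
- A Wittig reaction of F4 with the stabilised ylide 2-(triphenylphosphoranylidene)propanal in CH2Cl2 at rt should give the E enal 16.

Further compounds
F1 | step 6 | 2-(3-bromo-4-methoxyphenyl)-1-(2-hydroxy-4,6-dimethoxyphenyl)ethanone | COc1cc(O)c(C(=O)Cc2ccc(OC)c(Br)c2)c(OC)c1
F2 | step 6 | (E)-2-(3-bromo-4-methoxyphenyl)-3-(dimethylamino)-1-(2-hydroxy-4,6-dimethoxyphenyl)prop-2-en-1-one | COc1cc(O)c(C(=O)/C(=C/N(C)C)c2ccc(OC)c(Br)c2)c(OC)c1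
F3 | step 4 | methyl (E)-2-(3-bromo-4-methoxyphenyl)-3-chloroacrylate | COC(=O)/C(=C/Cl)c1ccc(OC)c(Br)c1
F4 | step 10 | 2-[2-acetoxy-5-(5,7-diacetoxy-4-oxo-4H-chromen-3-yl)phenyl]acetaldehyde | O=CCc1cc(-c2coc3cc(OC(C)=O)cc(OC(C)=O)c3c2=O)ccc1OC(C)=O
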